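## Retrosynthetic overview
1. Feature: the C10=C11 bond of the dibenzo[b,f]oxepine is shared with a dihydropyran. Cα = C10 carries the enol-ether oxygen and ring B; Cβ = C11 carries ring A and the cyclobutane CH. Opening the C10–O bond gives an oxepin-10-one plus a tertiary alcohol, and in that ketone Cβ is the only α-carbon that bears hydrogen.
2. Key disconnection: Cβ–C(ring A), the most crowded bond of the aromatic half (next to the cyclobutane CH and the CMe2 carbon). It is made as the last C–C bond, by palladium enolate arylation of a ring A chloride that the diaryl ether oxygen holds beside Cβ.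
3. The open-chain ketone comes from exo-face CuH conjugate reduction of a cyclobutylidene enone. That enone comes from aldol addition and dehydration between a diaryl ether acetophenone and a silylated bicyclo[3.2.0]heptan-6-one.
4. The bicyclic ketone comes from an enantioselective CuH reductive aldol cyclisation of 4,4-dimethyl-3-(3-oxobutyl)cyclobutenone, itself made by a dimethylketene/ethoxyacetylene [2+2] and a Grignard addition. The acetophenone comes from SNAr on methyl ethers, BBr3, silylation and a bromide-selective Stille prenylation.
5. Ring order: cyclobutene (step 1), cyclopentane (step 3), oxepinone (step 13), dihydropyran (step 14). Rings A and B are bought.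

Key step: step 13

**Labels.**
- Ring A is the chlorinated, prenylated ring; ring B carries the carbonyl.
- The bicycle is numbered as bicyclo[3.2.0]heptane: C1 and C5 are the ring-fusion CH carbons, C4 is the carbinol carbon, C6 is the carbon that bears Cβ, and C7 is CMe2.
- exo means the convex face (the side of the ring-fusion hydrogens); endo means the concave face.
- Ar = 2-[2-chloro-4-(3-methylbut-2-en-1-yl)-5-(triisopropylsilyloxy)phenoxy]-4-(triisopropylsilyloxy)phenyl.

**Assumption.** The sense of induction of a chiral CuH catalyst on a cyclobutenone is not known. (R)-DTBM-SEGPHOS is written for the (1S,4R,5S) series, and the antipodal ligand is taken if a test reaction shows the opposite sense.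

## Route

Step 1
Reactants: 1 isobutyryl chloride; 2 ethoxyacetylene
Product: 4 3-ethoxy-4,4-dimethylcyclobut-2-en-1-one, via dimethylketene 3 (not isolated)
Conditions: Et3N (1.3 equiv), hexanes–Et2O, 0 °C → reflux
Reagents that add atoms: none
Why: Triethylamine dehydrochlorinates 1 to dimethylketene, whose electrophilic central carbon bonds to the nucleophilic CH terminus of the ynol ether, so the thermal ketene–alkyne [2+2] cycloaddition should give only the 3-ethoxy regioisomer; no stereocentre is formed.

Step 2
Reactants: 4 3-ethoxy-4,4-dimethylcyclobut-2-en-1-one; 5 2-(2-bromoethyl)-2-methyl-1,3-dioxolane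
Product: 8 4,4-dimethyl-3-(3-oxobutyl)cyclobut-2-en-1-one, via Grignard reagent 6 (not isolated), via cyclobutenol adduct 7 (not isolated)
Conditions: Mg, THF, 25–30 °C; then 4, THF, −78 → 0 °C; then 2 M aq HCl, rt
Reagents that add atoms: water, O
Why: Stork–Danheiser-type transposition of a vinylogous ester, in which the Grignard reagent adds to the ring carbonyl, acid ionises the allylic alcohol with help of the ethoxy group, water captures the cation at the former C–OEt carbon and the dioxolane is hydrolysed in the same pot; because CMe2 flanks both electrophilic ring carbons, 1,2-addition/transposition and addition–elimination converge on the same enone.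

Step 3
Reactants: 8 4,4-dimethyl-3-(3-oxobutyl)cyclobut-2-en-1-one
Product: 10 (1S,4R,5S)-4-hydroxy-4,7,7-trimethylbicyclo[3.2.0]heptan-6-one (cis-fused; 4-OH endo; 4-CH3 exo), via diethoxymethylsilyl ether 9 (not isolated)
Conditions: Cu(OAc)2·H2O (5 mol %), (R)-DTBM-SEGPHOS (5.5 mol %), (EtO)2MeSiH (1.2 equiv), toluene, −25 °C; then 0.5 M aq HCl, THF, 0 °C
Reagents that add atoms: none
Why: Proposed new method: a ligated monovalent copper hydride should deliver hydride to the β-carbon of the strained enone (future C1) on the face chosen by the chiral bisphosphine, the copper cyclobutenolate then attacks the tethered methyl ketone through a closed, copper-bridged Zimmerman–Traxler-type transition state (five-membered ring, enolate C=C exocyclic to it) that can only give the cis ring fusion at C5 and places the new C4–O bond syn to the ring carbonyl (endo) with the methyl exo, and σ-bond metathesis of the copper alkoxide with the silane traps the aldolate against retro-aldol cleavage; the closest known reactions are the CuH-catalysed enantioselective reductive aldol cyclisation of β,β-disubstituted enones bearing a pendant ketone and copper-catalysed asymmetric conjugate additions to cyclobutenones, neither of which has been run as a reductive aldol on a four-membered enone.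

Step 4
Reactants: 10 (1S,4R,5S)-4-hydroxy-4,7,7-trimethylbicyclo[3.2.0]heptan-6-one
Product: 11 (1S,4R,5S)-4,7,7-trimethyl-4-(triethylsilyloxy)bicyclo[3.2.0]heptan-6-one
Conditions: Et3SiOTf, 2,6-lutidine, CH2Cl2, −78 → 0 °C
Reagents that add atoms: triethylsilyl trifluoromethanesulfonate, CC[Si](CC)(CC)OS(=O)(=O)C(F)(F)F
Why: A silyl triflate with a hindered pyridine base silylates even crowded tertiary alcohols without an alkoxide being formed, which avoids retro-aldol opening of the β-hydroxy ketone and leaves the stereocentres untouched.

Step 5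
Reactants: 12 2-chloro-5-methoxyphenol
Product: 13 4-bromo-2-chloro-5-methoxyphenol
Conditions: N-bromosuccinimide (1.0 equiv), MeCN, −20 → 0 °C
Reagents that add atoms: N-bromosuccinimide, O=C1CCC(=O)N1Br
Why: Electrophilic aromatic bromination should go para to the free hydroxyl and ortho to the methoxy group (C4), because the other doubly activated site (C6) lies between two oxygen substituents.

Step 6
Reactants: 13 4-bromo-2-chloro-5-methoxyphenol; 14 1-(2-fluoro-4-methoxyphenyl)ethan-1-one
Product: 15 1-[2-(4-bromo-2-chloro-5-methoxyphenoxy)-4-methoxyphenyl]ethan-1-one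
Conditions: K2CO3, DMF, 110 °C
Reagents that add atoms: none
Why: Nucleophilic aromatic substitution (addition–elimination) of the phenoxide at the fluoride ortho to the acetyl group, in which the methoxy group is meta to the reacting carbon and hardly retards it; methyl ethers are carried here because the fluoride released would strip aryl silyl ethers.

Step 7
Reactants: 15 1-[2-(4-bromo-2-chloro-5-methoxyphenoxy)-4-methoxyphenyl]ethan-1-one
Product: 16 1-[2-(4-bromo-2-chloro-5-hydroxyphenoxy)-4-hydroxyphenyl]ethan-1-one
Conditions: BBr3 (4 equiv), CH2Cl2, −78 °C → rt; aq work-up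
Reagents that add atoms: none
Why: Lewis acid cleavage of both aryl methyl ethers is placed before the acid-sensitive prenyl group is present, and the diaryl ether, the ketone and both aryl halides are inert to BBr3.

Step 8
Reactants: 16 1-[2-(4-bromo-2-chloro-5-hydroxyphenoxy)-4-hydroxyphenyl]ethan-1-one
Product: 17 1-{2-[4-bromo-2-chloro-5-(triisopropylsilyloxy)phenoxy]-4-(triisopropylsilyloxy)phenyl}ethan-1-one
Conditions: iPr3SiCl (2.5 equiv), imidazole (5 equiv), DMF, rt → 40 °C
Reagents that add atoms: chlorotriisopropylsilane, CC(C)[Si](Cl)(C(C)C)C(C)C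
Why: Imidazole-promoted silylation of phenols; triisopropylsilyl is preferred to smaller silyl groups because these aryl ethers must later survive an alkoxide base at 80 °C and still leave with fluoride.

Step 9
Reactants: 17 1-{2-[4-bromo-2-chloro-5-(triisopropylsilyloxy)phenoxy]-4-(triisopropylsilyloxy)phenyl}ethan-1-one; 18 tributyl(3-methylbut-2-en-1-yl)stannane
Product: 19 1-Ar-ethan-1-one (ArC(O)CH3)
Conditions: Pd(PPh3)4 (5 mol %), toluene, 110 °C
Reagents that add atoms: none
Why: Stille coupling, in which Pd(PPh3)4 inserts into C–Br but not into C–Cl and reductive elimination at the less substituted allyl terminus gives the linear prenyl arene, under neutral conditions that the ketone and the silyl ethers tolerate.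

Step 10
Reactants: 19 1-Ar-ethan-1-one; 11 (1S,4R,5S)-4,7,7-trimethyl-4-(triethylsilyloxy)bicyclo[3.2.0]heptan-6-one
Product: 20 1-Ar-2-[(1S,4R,5R,6R)-6-hydroxy-4,7,7-trimethyl-4-(triethylsilyloxy)bicyclo[3.2.0]heptan-6-yl]ethan-1-one (6-OH endo; side chain exo)
Conditions: LiN(SiMe3)2 (1.2 equiv), THF, −78 °C; then 11, −78 → −40 °C; AcOH quench at −78 °C
Reagents that add atoms: none
Why: Aldol addition of the only possible (methyl) enolate of 19 to the cyclobutanone is favoured by release of carbonyl angle strain, attack on the convex face sets a C6 centre that step 11 erases, and the cold acidic quench forestalls retro-aldol cleavage and silyl migration.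

Step 11
Reactants: 20 aldol adduct
Product: 22 1-Ar-2-[(1S,4R,5R)-4,7,7-trimethyl-4-(triethylsilyloxy)bicyclo[3.2.0]heptan-6-ylidene]ethan-1-one (E/Z mixture), via tertiary mesylate 21 (not isolated)
Conditions: MsCl (3 equiv), Et3N (6 equiv), CH2Cl2, 0 °C → rt
Reagents that add atoms: none
Why: Mesylation of the tertiary alcohol through the small electrophile sulfene, followed by E1cB elimination via the ketone enolate, should give the conjugated exocyclic enone rather than the strained cyclobutene; the alkene geometry has no bearing on the next step.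

Step 12
Reactants: 22 cyclobutylidene enone
Product: 23 1-Ar-2-[(1S,4R,5R,6R)-4,7,7-trimethyl-4-(triethylsilyloxy)bicyclo[3.2.0]heptan-6-yl]ethan-1-one (side chain endo, cis to the C4 oxygen)
Conditions: Cu(OAc)2·H2O (5 mol %), 1,2-bis(diphenylphosphino)benzene (5 mol %), (EtO)2MeSiH (2 equiv), t-BuOH (2 equiv), toluene, rt
Reagents that add atoms: none
Why: Copper hydride-catalysed conjugate reduction spares the prenyl group, C–Cl and the silyl ethers, and the bulky ligated CuH can reach the β-carbon C6 only from the convex exo face (the endo face is shielded by the cyclopentane ring and its endo OSiEt3 group), so hydrogen ends up exo and the CH2C(O)Ar chain endo.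

Step 13
Reactants: 23 open-chain chloro ketone
Product: 24 2-(3-methylbut-2-en-1-yl)-3,7-bis(triisopropylsilyloxy)-11-[4,7,7-trimethyl-4-(triethylsilyloxy)bicyclo[3.2.0]heptan-6-yl]dibenzo[b,f]oxepin-10(11H)-one (bicyclic unit as in 23; one C11 epimer drawn arbitrarily)
Conditions: Pd2(dba)3 (5 mol %), XPhos (12 mol %), NaOtBu (2.2 equiv), toluene (degassed), 80 °C
Reagents that add atoms: none
Why: Zerovalent palladium carrying the bulky, electron-rich XPhos inserts into the only carbon–halogen bond (ring A C–Cl), tert-butoxide turns the ketone into its enolate, chloride on palladium is exchanged for the enolate, and C–C reductive elimination from the C-bound arylpalladium enolate forms Cβ–C(ring A). This is the palladium-catalysed intramolecular α-arylation of ketones, a known reaction type for aryl chlorides and for closures to dibenzo[b,f]oxepin-10(11H)-ones. The seven-membered ring closes in the enolendo sense (Cα and Cβ both become ring members) through an eight-membered palladacycle that the diaryl ether pre-organises. The new stereocentre C11 is not controlled: it forms under the bias of C6, can equilibrate through the product enolate, and becomes sp2 in step 14. Regioselectivity and mono-arylation are secured by the substrate, since Cβ is the only enolisable carbon and the molecule holds a single aryl halide. The selectivity that has to be won is reductive elimination over β-hydride elimination towards C6–H and over O-arylation, and the large biaryl phosphine favours it.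

Step 14
Reactants: 24 11-substituted oxepinone
Product: 27 bis(triisopropylsilyl) ether of the target, via hydroxy ketone 25 (not isolated), via cyclic hemiketal 26 (not isolated)
Conditions: pyridinium p-toluenesulfonate (0.3 equiv), MeOH–CH2Cl2 1:1, 40 °C; then solvent change to toluene, 4 Å molecular sieves, 80 °C
Reagents that add atoms: none
Why: Mild acid methanolysis removes the alkyl triethylsilyl ether while the aryl triisopropylsilyl ethers stay, the freed endo alcohol adds to the cis-disposed C10 ketone (six-membered hemiketal), and loss of water through an oxocarbenium ion stabilised by ring B, then of the C11 proton, gives the tetrasubstituted enol ether conjugated with both arenes; the pyridinium salt is too weak to ionise the tertiary C–O bond or protonate the prenyl group, and the phenol next to the prenyl group is still masked, so chroman formation is excluded.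

Step 15
Reactants: 27 bis(triisopropylsilyl) ether of the target
Product: 28 CNP0185814.1
Conditions: Bu4NF (2.5 equiv), AcOH (2.5 equiv), THF, 0 °C
Reagents that add atoms: none
Why: Fluoride cleaves aryl silyl ethers rapidly at 0 °C, acetic acid buffers the phenoxides, and the enol ether, the prenyl group and all four stereocentres are inert to these conditions.

## Compound list
1 | isobutyryl chloride | CC(C)C(Cl)=O | starting material
2 | ethoxyacetylene | CCOC#C | starting material
3 | dimethylketene | CC(C)=C=O | intermediate
4 | 3-ethoxy-4,4-dimethylcyclobut-2-en-1-one | CCOC1=CC(=O)C1(C)C | intermediate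
5 | 2-(2-bromoethyl)-2-methyl-1,3-dioxolane | CC1(CCBr)OCCO1 | starting material
6 | [2-(2-methyl-1,3-dioxolan-2-yl)ethyl]magnesium bromide | CC1(CC[Mg]Br)OCCO1 | intermediate
7 | 3-ethoxy-4,4-dimethyl-1-[2-(2-methyl-1,3-dioxolan-2-yl)ethyl]cyclobut-2-en-1-ol (racemic) | CCOC1=CC(O)(CCC2(C)OCCO2)C1(C)C | intermediate
8 | 4,4-dimethyl-3-(3-oxobutyl)cyclobut-2-en-1-one | CC(=O)CCC1=CC(=O)C1(C)C | intermediate
9 | (1S,4R,5S)-4-[diethoxy(methyl)silyloxy]-4,7,7-trimethylbicyclo[3.2.0]heptan-6-one | O=C1[C@H]2[C@H](CC[C@@]2(C)O[Si](C)(OCC)OCC)C1(C)C | intermediate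
10 | (1S,4R,5S)-4-hydroxy-4,7,7-trimethylbicyclo[3.2.0]heptan-6-one | O=C1[C@H]2[C@H](CC[C@@]2(C)O)C1(C)C | intermediate
11 | (1S,4R,5S)-4,7,7-trimethyl-4-(triethylsilyloxy)bicyclo[3.2.0]heptan-6-one | O=C1[C@H]2[C@H](CC[C@@]2(C)O[Si](CC)(CC)CC)C1(C)C | intermediate
12 | 2-chloro-5-methoxyphenol | COc1ccc(Cl)c(O)c1 | starting material
13 | 4-bromo-2-chloro-5-methoxyphenol | COc1cc(O)c(Cl)cc1Br | intermediate
14 | 1-(2-fluoro-4-methoxyphenyl)ethan-1-one | CC(=O)c1ccc(OC)cc1F | starting material
15 | 1-[2-(4-bromo-2-chloro-5-methoxyphenoxy)-4-methoxyphenyl]ethan-1-one | CC(=O)c1ccc(OC)cc1Oc1cc(OC)c(Br)cc1Cl | intermediate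
16 | 1-[2-(4-bromo-2-chloro-5-hydroxyphenoxy)-4-hydroxyphenyl]ethan-1-one | CC(=O)c1ccc(O)cc1Oc1cc(O)c(Br)cc1Cl | intermediate
17 | 1-{2-[4-bromo-2-chloro-5-(triisopropylsilyloxy)phenoxy]-4-(triisopropylsilyloxy)phenyl}ethan-1-one | CC(=O)c1ccc(O[Si](C(C)C)(C(C)C)C(C)C)cc1Oc1cc(O[Si](C(C)C)(C(C)C)C(C)C)c(Br)cc1Cl | intermediate
18 | tributyl(3-methylbut-2-en-1-yl)stannane | CCCC[Sn](CCCC)(CCCC)CC=C(C)C | starting material
19 | 1-{2-[2-chloro-4-(3-methylbut-2-en-1-yl)-5-(triisopropylsilyloxy)phenoxy]-4-(triisopropylsilyloxy)phenyl}ethan-1-one | CC(=O)c1ccc(O[Si](C(C)C)(C(C)C)C(C)C)cc1Oc1cc(O[Si](C(C)C)(C(C)C)C(C)C)c(CC=C(C)C)cc1Cl | intermediate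
20 | aldol adduct, 6-OH endo and CH2C(O)Ar exo on C6 | CC(C)=CCc1cc(Cl)c(cc1O[Si](C(C)C)(C(C)C)C(C)C)Oc1cc(O[Si](C(C)C)(C(C)C)C(C)C)ccc1C(=O)C[C@@]2(O)[C@H]3[C@H](CC[C@@]3(C)O[Si](CC)(CC)CC)C2(C)C | intermediate
21 | methanesulfonate of 20 | CC(C)=CCc1cc(Cl)c(cc1O[Si](C(C)C)(C(C)C)C(C)C)Oc1cc(O[Si](C(C)C)(C(C)C)C(C)C)ccc1C(=O)C[C@@]2(OS(C)(=O)=O)[C@H]3[C@H](CC[C@@]3(C)O[Si](CC)(CC)CC)C2(C)C | intermediate
22 | cyclobutylidene enone (E/Z mixture, geometry left open) | CC(C)=CCc1cc(Cl)c(cc1O[Si](C(C)C)(C(C)C)C(C)C)Oc1cc(O[Si](C(C)C)(C(C)C)C(C)C)ccc1C(=O)C=C2[C@H]3[C@H](CC[C@@]3(C)O[Si](CC)(CC)CC)C2(C)C | intermediate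
23 | open-chain chloro ketone, key-step precursor (Cβ endo on C6) | CC(C)=CCc1cc(Cl)c(cc1O[Si](C(C)C)(C(C)C)C(C)C)Oc1cc(O[Si](C(C)C)(C(C)C)C(C)C)ccc1C(=O)C[C@@H]2[C@H]3[C@H](CC[C@@]3(C)O[Si](CC)(CC)CC)C2(C)C | intermediate
24 | 11-substituted dibenzo[b,f]oxepin-10(11H)-one, key-step product (one C11 epimer drawn) | CC(C)=CCc1cc2c(cc1O[Si](C(C)C)(C(C)C)C(C)C)Oc1cc(O[Si](C(C)C)(C(C)C)C(C)C)ccc1C(=O)[C@H]2[C@@H]2[C@H]3[C@H](CC[C@@]3(C)O[Si](CC)(CC)CC)C2(C)C | intermediate
25 | tertiary alcohol from 24 (one C11 epimer drawn) | CC(C)=CCc1cc2c(cc1O[Si](C(C)C)(C(C)C)C(C)C)Oc1cc(O[Si](C(C)C)(C(C)C)C(C)C)ccc1C(=O)[C@H]2[C@@H]2[C@H]3[C@H](CC[C@@]3(C)O)C2(C)C | intermediate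
26 | cyclic hemiketal (C10 and C11 left open) | CC(C)=CCc1cc2c(cc1O[Si](C(C)C)(C(C)C)C(C)C)Oc1cc(O[Si](C(C)C)(C(C)C)C(C)C)ccc1C1(O)C2[C@@H]2[C@H]3[C@H](CC[C@@]3(C)O1)C2(C)C | intermediate
27 | bis(triisopropylsilyl) ether of the target | CC(C)=CCc1cc2c(cc1O[Si](C(C)C)(C(C)C)C(C)C)Oc1cc(O[Si](C(C)C)(C(C)C)C(C)C)ccc1C1=C2[C@@H]2[C@H]3[C@H](CC[C@@]3(C)O1)C2(C)C | intermediate
28 | CNP0185814.1 | CC(C)=CCc1cc2c(cc1O)Oc1cc(O)ccc1C1=C2[C@@H]2[C@H]3[C@H](CC[C@@]3(C)O1)C2(C)C | target

## Step count and risks
Total step count: 15. Longest linear sequence: 11 steps (steps 5–15). The bicyclic branch (steps 1–4) joins at step 10.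

**Step 3 (labelled step).**
- What may go wrong: the ligand may discriminate the two enone faces poorly. Hydrosilylation of one of the ketone carbonyls may compete with conjugate reduction. The copper enolate may be quenched before it reaches the methyl ketone.
- Fallback (known chemistry), from 8 back to 10: the catalytic asymmetric step is given up. The ring C=C is hydrogenated (H2, Pd/C, EtOAc) to racemic 2,2-dimethyl-3-(3-oxobutyl)cyclobutan-1-one F1.
- The cyclopentane is then closed by a base-mediated intramolecular aldol addition under equilibrating conditions (catalytic KOtBu, t-BuOH–THF, 0 °C). Only the cyclobutanone CH2 can reach the methyl ketone through a five-membered transition state, and the smaller OH takes the concave position.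
- The racemate is separated by preparative chromatography on a chiral stationary phase. (1R,4S,5R)-4-hydroxy-4,7,7-trimethylbicyclo[3.2.0]heptan-6-one F2 is discarded, and the route is rejoined at 10.

**Step 13 (key step).**
- What may go wrong: insertion into the electron-rich, ortho-oxygenated C–Cl bond may be slow. Crowding of Cβ by the C7 methyl groups and the endo OSiEt3 group may retard enolate transfer and reductive elimination, so that β-hydride elimination and net hydrodechlorination take over. The alkoxide may also attack the aryl silyl ethers.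
- Fallback, from 23 back to 24: the same bond is made without an alkylpalladium species, by the photostimulated radical-chain (SRN1) arylation of the preformed potassium enolate (KN(SiMe3)2, liquid NH3–THF, −33 °C, 350 nm). Electron transfer cleaves C–Cl and the aryl radical adds to the enolate carbon.
- This reaction type is known for closing medium rings by intramolecular enolate arylation. No new compound is made (F0).

**Step 10.**
- What may go wrong: proton transfer from the cyclobutanone may occur instead of addition, followed by loss of the β-silyloxy group. Retro-aldol cleavage may occur on warming. The triethylsilyl group may migrate to the neighbouring new alkoxide, which would also block step 11.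
- Fallback, from 19 back to 22: the lithium enolate of 19 is C-phosphorylated with ClP(OEt)2 and oxidised in air to diethyl [2-Ar-2-oxoethyl]phosphonate F3.
- A Horner–Wadsworth–Emmons olefination of 11 follows (NaH, THF, reflux). It expels the oxygen through an oxaphosphetane inside the molecule and rejoins the route directly at enone 22, bypassing 20 and 21.

Further compounds
F1 | step 3 | racemic 2,2-dimethyl-3-(3-oxobutyl)cyclobutan-1-one | CC(=O)CCC1CC(=O)C1(C)C
F2 | step 3 | (1R,4S,5R)-4-hydroxy-4,7,7-trimethylbicyclo[3.2.0]heptan-6-one | O=C1[C@@H]2[C@@H](CC[C@]2(C)O)C1(C)C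
F0 | step 13 | none | none
F3 | step 10 | diethyl [2-Ar-2-oxoethyl]phosphonate | CCOP(=O)(OCC)CC(=O)c1ccc(O[Si](C(C)C)(C(C)C)C(C)C)cc1Oc1cc(O[Si](C(C)C)(C(C)C)C(C)C)c(CC=C(C)C)cc1Cl
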